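The route rests on cutting the oxolane (O1, C12–C15; chain numbered from the benzylic carbon C1) between its ring methylene C13 and the carbinol carbon C14, which reveals a β-alkoxy ketone made from two esters. In the key step the alkoxide of methyl 2-hydroxy-2-methylpropanoate adds to C12 of a geraniol-derived dienoate, and the resulting C13 enolate is acylated by the non-enolisable ester carbon C14. This tandem oxa-Michael/Dieckmann annulation forms the ether and the C13–C14 bond and delivers the complete 5,5-dimethyl-4-oxooxolane in one operation. It exploits the 1,3-relationship of O1 and the C14 oxygen across C13 and the gem-dimethyl carbon C15. Reagent-controlled reduction, asymmetric propargylation and carboalumination/benzyl coupling complete the chain.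

Key step: step 4

Remark: the annulation gives the oxolanone as a racemate at C12, so the reagent-controlled reduction in step 6 is divergent and at most half of the material can reach the required (12S,14S) isomer.

Step 1
Reactants: 1 geraniol
Product: 2 tert-butyl{[(2E)-3,7-dimethylocta-2,6-dien-1-yl]oxy}dimethylsilane
Conditions: t-BuMe2SiCl, imidazole, DMF, 0 °C to rt
Reagents that add atoms: tert-butyldimethylsilyl chloride CC(C)(C)[Si](C)(C)Cl
Why: Silylation of the primary allylic alcohol masks the C5 oxygen against the basic annulation and creates no stereocentre.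

Step 2
Reactants: 2 tert-butyl{[(2E)-3,7-dimethylocta-2,6-dien-1-yl]oxy}dimethylsilane
Product: 4 (2E,6E)-8-[(tert-butyldimethylsilyl)oxy]-2,6-dimethylocta-2,6-dienal, via allylic alcohol 3 (not isolated)
Conditions: SeO2 (0.3 equiv), t-BuOOH, CH2Cl2, rt; then MnO2, CH2Cl2, rt
Reagents that add atoms: tert-butyl hydroperoxide CC(C)(C)OO
Why: Riley allylic oxidation should attack the (E)-methyl group of the terminal trisubstituted alkene through an ene/[2,3]-sigmatropic sequence that keeps the E geometry, and MnO2 then takes the allylic alcohol to the enal whose carbonyl carbon becomes C12.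

Step 3
Reactants: 4 (2E,6E)-8-[(tert-butyldimethylsilyl)oxy]-2,6-dimethylocta-2,6-dienal; 5 methyl (triphenylphosphoranylidene)acetate
Product: 6 methyl (2E,4E,8E)-10-[(tert-butyldimethylsilyl)oxy]-4,8-dimethyldeca-2,4,8-trienoate
Conditions: toluene, 80 °C
Reagents that add atoms: none
Why: Wittig olefination with a stabilised ylide should give the (E)-configured C12=C13 enoate and brings in C13 together with its ester activating group.

Step 4
Reactants: 6 methyl (2E,4E,8E)-10-[(tert-butyldimethylsilyl)oxy]-4,8-dimethyldeca-2,4,8-trienoate; 7 methyl 2-hydroxy-2-methylpropanoate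
Product: 9 methyl 2-[(2E,6E)-8-[(tert-butyldimethylsilyl)oxy]-6-methylocta-2,6-dien-2-yl]-5,5-dimethyl-4-oxooxolane-3-carboxylate (racemic), via oxa-Michael adduct 8 (not isolated)
Conditions: NaH (1.2 equiv), THF–DMSO, 0 °C to rt; AcOH quench
Reagents that add atoms: none
Why: The sodium alkoxide of 7 adds reversibly to C12 (the β-carbon) of dienoate 6, and the ester enolate so formed at C13 attacks the neighbouring ester carbonyl C14, expels methoxide and ends as the stabilised β-keto ester enolate, which pulls all preceding equilibria forward. The closest known reaction type is the tandem oxa-Michael/Dieckmann annulation of α-hydroxy esters with acrylates and crotonates to 4-oxooxolane-3-carboxylates. The oxolane closes in a 5-exo-trig mode, the enolate carbon C13 attacking the C14 carbonyl whose oxygen stays outside the ring. The new stereocentre C12 is formed without control, so 9 is racemic (C13 is an epimerisable β-keto ester centre that is lost in step 5), and absolute configuration is imposed in step 6. The step needs 1,4- over 1,6-addition and cross- over self-condensation: the 1,6-adduct has no five-membered closure open to it and reverts, 7 has no α-hydrogen and cannot enolise, and the gem-dimethyl group at C15 favours ring closure.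

Step 5
Reactants: 9 methyl 2-[(2E,6E)-8-[(tert-butyldimethylsilyl)oxy]-6-methylocta-2,6-dien-2-yl]-5,5-dimethyl-4-oxooxolane-3-carboxylate (racemic)
Product: 10 5-[(2E,6E)-8-[(tert-butyldimethylsilyl)oxy]-6-methylocta-2,6-dien-2-yl]-2,2-dimethyloxolan-3-one (racemic)
Conditions: NaCl, H2O, DMSO, 130 °C
Reagents that add atoms: none
Why: Krapcho dealkoxycarbonylation of the β-keto ester removes the activating ester from C13 under neutral conditions and leaves the oxolan-3-one with C13 as a methylene group.

Step 6
Reactants: 10 5-[(2E,6E)-8-[(tert-butyldimethylsilyl)oxy]-6-methylocta-2,6-dien-2-yl]-2,2-dimethyloxolan-3-one (racemic)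
Product: 11 (3S,5S)-5-[(2E,6E)-8-[(tert-butyldimethylsilyl)oxy]-6-methylocta-2,6-dien-2-yl]-2,2-dimethyloxolan-3-ol
Conditions: (R)-tetrahydro-1-methyl-3,3-diphenyl-1H,3H-pyrrolo[1,2-c][1,3,2]oxazaborole (0.5 equiv), catecholborane, toluene, −78 °C; aqueous NaOH; chromatography
Reagents that add atoms: none
Why: In this Corey–Bakshi–Shibata reduction the (R)-catalyst should deliver hydride to the face of the C14 carbonyl that gives the (S)-carbinol (quaternary C15 as the large group), which in the (12S)-enantiomer of 10 is also the less hindered face anti to the alkenyl group and gives cis-11, while the (12R)-enantiomer should be converted into the (3S,5R)-trans diastereomer that is removed by chromatography.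

Step 7
Reactants: 11 (3S,5S)-5-[(2E,6E)-8-[(tert-butyldimethylsilyl)oxy]-6-methylocta-2,6-dien-2-yl]-2,2-dimethyloxolan-3-ol
Product: 12 (2E,6E)-7-[(2S,4S)-4-hydroxy-5,5-dimethyloxolan-2-yl]-3-methylocta-2,6-dien-1-ol
Conditions: Bu4NF, THF, 0 °C
Reagents that add atoms: none
Why: Fluoride-mediated desilylation frees the primary allylic alcohol at C5 and leaves the oxolane and both stereocentres untouched.

Step 8
Reactants: 12 (2E,6E)-7-[(2S,4S)-4-hydroxy-5,5-dimethyloxolan-2-yl]-3-methylocta-2,6-dien-1-ol
Product: 13 (2E,6E)-7-[(2S,4S)-4-hydroxy-5,5-dimethyloxolan-2-yl]-3-methylocta-2,6-dienal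
Conditions: MnO2, CH2Cl2, rt
Reagents that add atoms: none
Why: MnO2 is a chemoselective oxidant for allylic alcohols, so only the C5 alcohol should be oxidised to the (E)-enal while the hindered saturated C14 hydroxyl stays.

Step 9
Reactants: 13 (2E,6E)-7-[(2S,4S)-4-hydroxy-5,5-dimethyloxolan-2-yl]-3-methylocta-2,6-dienal; 14 4,4,5,5-tetramethyl-2-(propa-1,2-dien-1-yl)-1,3,2-dioxaborolane
Product: 15 (4R,5E,9E)-10-[(2S,4S)-4-hydroxy-5,5-dimethyloxolan-2-yl]-6-methylundeca-5,9-dien-1-yn-4-ol
Conditions: (R)-3,3'-bis(2,4,6-triisopropylphenyl)-1,1'-binaphthalene-2,2'-diyl hydrogen phosphate (10 mol%), 4 Å molecular sieves, toluene, −20 °C; aqueous work-up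
Reagents that add atoms: none
Why: Chiral phosphoric acid catalysed propargylation with the allenylboronate (SE2' addition through a six-membered transition state held by the catalyst) should attack the Re face of the aldehyde and set C5 as R under catalyst control, the antipode of the catalyst being used if a model aldehyde shows the opposite sense.

Step 10
Reactants: 16 4-methoxy-2-methylphenol
Product: 17 2-hydroxy-5-methoxy-3-methylbenzaldehyde
Conditions: MgCl2, Et3N, paraformaldehyde, MeCN, reflux; aqueous HCl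
Reagents that add atoms: paraformaldehyde (formaldehyde) C=O
Why: In this magnesium-mediated ortho-formylation the magnesium phenoxide directs formaldehyde to the only free ortho position and a second equivalent of formaldehyde oxidises the benzylic alkoxide to the aldehyde by hydride transfer.

Step 11
Reactants: 17 2-hydroxy-5-methoxy-3-methylbenzaldehyde
Product: 18 2-[(tert-butyldimethylsilyl)oxy]-5-methoxy-3-methylbenzaldehyde
Conditions: t-BuMe2SiCl, imidazole, 4-(dimethylamino)pyridine (cat.), DMF, 40 °C
Reagents that add atoms: tert-butyldimethylsilyl chloride CC(C)(C)[Si](C)(C)Cl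
Why: Silylation of the phenol gives a protecting group that should survive Me3Al and can be cleaved at the end by buffered fluoride without harming the allylic acetate.

Step 12
Reactants: 18 2-[(tert-butyldimethylsilyl)oxy]-5-methoxy-3-methylbenzaldehyde
Product: 19 {2-[(tert-butyldimethylsilyl)oxy]-5-methoxy-3-methylphenyl}methanol
Conditions: i-Bu2AlH, CH2Cl2, −78 °C; aqueous potassium sodium tartrate
Reagents that add atoms: none
Why: Hydride reduction of the aldehyde with i-Bu2AlH at low temperature gives the benzylic alcohol as an aluminium alkoxide, which disfavours migration of the silyl group from the phenol to the benzylic oxygen.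

Step 13
Reactants: 19 {2-[(tert-butyldimethylsilyl)oxy]-5-methoxy-3-methylphenyl}methanol
Product: 20 tert-butyl[2-(chloromethyl)-4-methoxy-6-methylphenoxy]dimethylsilane
Conditions: SOCl2, pyridine, CH2Cl2, 0 °C
Reagents that add atoms: thionyl chloride O=S(Cl)Cl
Why: Deoxychlorination of the electron-rich benzylic alcohol with SOCl2 buffered by pyridine should give the benzylic chloride needed as the coupling electrophile.

Step 14
Reactants: 15 (4R,5E,9E)-10-[(2S,4S)-4-hydroxy-5,5-dimethyloxolan-2-yl]-6-methylundeca-5,9-dien-1-yn-4-ol; 20 tert-butyl[2-(chloromethyl)-4-methoxy-6-methylphenoxy]dimethylsilane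
Product: 22 (2E,5R,6E,10E)-1-{2-[(tert-butyldimethylsilyl)oxy]-5-methoxy-3-methylphenyl}-11-[(2S,4S)-4-hydroxy-5,5-dimethyloxolan-2-yl]-3,7-dimethyldodeca-2,6,10-trien-5-ol, via alkenylalane 21 (not isolated)
Conditions: Me3Al (4 equiv), Cp2ZrCl2 (0.25 equiv), CH2Cl2, 0 °C to rt; then 20, Pd(PPh3)4 (5 mol%), THF, rt; aqueous potassium sodium tartrate
Reagents that add atoms: trimethylaluminium C[Al](C)C
Why: Zirconium-catalysed methylalumination adds methyl and aluminium syn across the terminal alkyne with aluminium on the terminal carbon (both hydroxyls travel as aluminium alkoxides), and the palladium-catalysed Negishi-type coupling of the alkenylalane with benzylic chloride 20 retains the geometry, so the C2=C3 bond should be E.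

Step 15
Reactants: 22 (2E,5R,6E,10E)-1-{2-[(tert-butyldimethylsilyl)oxy]-5-methoxy-3-methylphenyl}-11-[(2S,4S)-4-hydroxy-5,5-dimethyloxolan-2-yl]-3,7-dimethyldodeca-2,6,10-trien-5-ol
Product: 23 (2E,5R,6E,10E)-1-{2-[(tert-butyldimethylsilyl)oxy]-5-methoxy-3-methylphenyl}-11-[(2S,4S)-4-hydroxy-5,5-dimethyloxolan-2-yl]-3,7-dimethyldodeca-2,6,10-trien-5-yl acetate
Conditions: Ac2O (1.2 equiv), pyridine, CH2Cl2, 0 °C
Reagents that add atoms: acetic anhydride CC(=O)OC(C)=O
Why: Acylation should be selective for the unhindered allylic C5 hydroxyl because the C14 hydroxyl sits on the ring next to the quaternary C15, and C5 keeps its R configuration since the C–O bond is not broken.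

Step 16
Reactants: 23 (2E,5R,6E,10E)-1-{2-[(tert-butyldimethylsilyl)oxy]-5-methoxy-3-methylphenyl}-11-[(2S,4S)-4-hydroxy-5,5-dimethyloxolan-2-yl]-3,7-dimethyldodeca-2,6,10-trien-5-yl acetate
Product: 24 (2E,5R,6E,10E)-1-(2-hydroxy-5-methoxy-3-methylphenyl)-11-[(2S,4S)-4-hydroxy-5,5-dimethyloxolan-2-yl]-3,7-dimethyldodeca-2,6,10-trien-5-yl acetate
Conditions: Bu4NF, AcOH, THF, 0 °C
Reagents that add atoms: none
Why: Acetic-acid-buffered fluoride desilylation cleaves the aryl silyl ether quickly (phenoxide is the better leaving group on silicon) while the secondary allylic acetate should be stable under these conditions.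

Compound list
1 | geraniol, (2E)-3,7-dimethylocta-2,6-dien-1-ol | OC/C=C(\C)CCC=C(C)C | starting material
2 | tert-butyl{[(2E)-3,7-dimethylocta-2,6-dien-1-yl]oxy}dimethylsilane | CC(C)(C)[Si](C)(C)OC/C=C(\C)CCC=C(C)C | intermediate
3 | (2E,6E)-8-[(tert-butyldimethylsilyl)oxy]-2,6-dimethylocta-2,6-dien-1-ol | CC(C)(C)[Si](C)(C)OC/C=C(\C)CC/C=C(\C)CO | intermediate
4 | (2E,6E)-8-[(tert-butyldimethylsilyl)oxy]-2,6-dimethylocta-2,6-dienal | CC(C)(C)[Si](C)(C)OC/C=C(\C)CC/C=C(\C)C=O | intermediate
5 | methyl (triphenylphosphoranylidene)acetate | COC(=O)C=P(c1ccccc1)(c1ccccc1)c1ccccc1 | starting material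
6 | methyl (2E,4E,8E)-10-[(tert-butyldimethylsilyl)oxy]-4,8-dimethyldeca-2,4,8-trienoate | CC(C)(C)[Si](C)(C)OC/C=C(\C)CC/C=C(\C)/C=C/C(=O)OC | intermediate
7 | methyl 2-hydroxy-2-methylpropanoate | COC(=O)C(C)(C)O | starting material
8 | methyl (4E,8E)-10-[(tert-butyldimethylsilyl)oxy]-3-[(1-methoxy-2-methyl-1-oxopropan-2-yl)oxy]-4,8-dimethyldeca-4,8-dienoate (racemic; present as its sodium enolate) | CC(C)(C)[Si](C)(C)OC/C=C(\C)CC/C=C(\C)C(CC(=O)OC)OC(C)(C)C(=O)OC | intermediate
9 | methyl 2-[(2E,6E)-8-[(tert-butyldimethylsilyl)oxy]-6-methylocta-2,6-dien-2-yl]-5,5-dimethyl-4-oxooxolane-3-carboxylate (racemic, keto and enol forms) | CC(C)(C)[Si](C)(C)OC/C=C(\C)CC/C=C(\C)C1OC(C)(C)C(=O)C1C(=O)OC | intermediate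
10 | 5-[(2E,6E)-8-[(tert-butyldimethylsilyl)oxy]-6-methylocta-2,6-dien-2-yl]-2,2-dimethyloxolan-3-one (racemic) | CC(C)(C)[Si](C)(C)OC/C=C(\C)CC/C=C(\C)C1CC(=O)C(C)(C)O1 | intermediate
11 | (3S,5S)-5-[(2E,6E)-8-[(tert-butyldimethylsilyl)oxy]-6-methylocta-2,6-dien-2-yl]-2,2-dimethyloxolan-3-ol | CC(C)(C)[Si](C)(C)OC/C=C(\C)CC/C=C(\C)[C@@H]1C[C@H](O)C(C)(C)O1 | intermediate
12 | (2E,6E)-7-[(2S,4S)-4-hydroxy-5,5-dimethyloxolan-2-yl]-3-methylocta-2,6-dien-1-ol | OC/C=C(\C)CC/C=C(\C)[C@@H]1C[C@H](O)C(C)(C)O1 | intermediate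
13 | (2E,6E)-7-[(2S,4S)-4-hydroxy-5,5-dimethyloxolan-2-yl]-3-methylocta-2,6-dienal | O=C/C=C(\C)CC/C=C(\C)[C@@H]1C[C@H](O)C(C)(C)O1 | intermediate
14 | 4,4,5,5-tetramethyl-2-(propa-1,2-dien-1-yl)-1,3,2-dioxaborolane (allenylboronic acid pinacol ester) | C=C=CB1OC(C)(C)C(C)(C)O1 | starting material
15 | (4R,5E,9E)-10-[(2S,4S)-4-hydroxy-5,5-dimethyloxolan-2-yl]-6-methylundeca-5,9-dien-1-yn-4-ol | C#CC[C@H](/C=C(\C)CC/C=C(\C)[C@@H]1C[C@H](O)C(C)(C)O1)O | intermediate
16 | 4-methoxy-2-methylphenol | COc1ccc(O)c(C)c1 | starting material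
17 | 2-hydroxy-5-methoxy-3-methylbenzaldehyde | COc1cc(C)c(O)c(C=O)c1 | intermediate
18 | 2-[(tert-butyldimethylsilyl)oxy]-5-methoxy-3-methylbenzaldehyde | COc1cc(C)c(O[Si](C)(C)C(C)(C)C)c(C=O)c1 | intermediate
19 | {2-[(tert-butyldimethylsilyl)oxy]-5-methoxy-3-methylphenyl}methanol | COc1cc(C)c(O[Si](C)(C)C(C)(C)C)c(CO)c1 | intermediate
20 | tert-butyl[2-(chloromethyl)-4-methoxy-6-methylphenoxy]dimethylsilane | COc1cc(C)c(O[Si](C)(C)C(C)(C)C)c(CCl)c1 | intermediate
21 | (E)-alkenyl(dimethyl)alane from 15, both hydroxyls as dimethylaluminium alkoxides | C[Al](C)/C=C(\C)C[C@H](/C=C(\C)CC/C=C(\C)[C@@H]1C[C@H](O[Al](C)C)C(C)(C)O1)O[Al](C)C | intermediate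
22 | (2E,5R,6E,10E)-1-{2-[(tert-butyldimethylsilyl)oxy]-5-methoxy-3-methylphenyl}-11-[(2S,4S)-4-hydroxy-5,5-dimethyloxolan-2-yl]-3,7-dimethyldodeca-2,6,10-trien-5-ol | COc1cc(C)c(O[Si](C)(C)C(C)(C)C)c(C/C=C(\C)C[C@H](/C=C(\C)CC/C=C(\C)[C@@H]2C[C@H](O)C(C)(C)O2)O)c1 | intermediate
23 | (2E,5R,6E,10E)-1-{2-[(tert-butyldimethylsilyl)oxy]-5-methoxy-3-methylphenyl}-11-[(2S,4S)-4-hydroxy-5,5-dimethyloxolan-2-yl]-3,7-dimethyldodeca-2,6,10-trien-5-yl acetate | COc1cc(C)c(O[Si](C)(C)C(C)(C)C)c(C/C=C(\C)C[C@H](/C=C(\C)CC/C=C(\C)[C@@H]2C[C@H](O)C(C)(C)O2)OC(C)=O)c1 | intermediate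
24 | (2E,5R,6E,10E)-1-(2-hydroxy-5-methoxy-3-methylphenyl)-11-[(2S,4S)-4-hydroxy-5,5-dimethyloxolan-2-yl]-3,7-dimethyldodeca-2,6,10-trien-5-yl acetate | COc1cc(C)c(O)c(C/C=C(\C)C[C@H](/C=C(\C)CC/C=C(\C)[C@@H]2C[C@H](O)C(C)(C)O2)OC(C)=O)c1 | target

Total step count: 16. Longest linear sequence: 12 steps (steps 1 to 9 and 14 to 16); steps 10 to 13 prepare the aryl fragment.

Steps most likely to fail

Step 4. The oxa-Michael equilibrium of the hindered tertiary alkoxide may lie on the side of the dienoate, so that base-induced deconjugation, oligomerisation or 1,6-addition of 6 outruns the Dieckmann closure. The fallback sets out from 4 and comes back at 9, and it makes the ether without base. Alcohol 7 is silylated (Me3SiCl, Et3N, CH2Cl2) to methyl 2-methyl-2-[(trimethylsilyl)oxy]propanoate F1. Enal 4, F1 and commercial 1-methoxy-1-(trimethylsilyloxy)ethene are combined with catalytic Me3SiOTf in CH2Cl2 at −78 °C. The oxocarbenium ion formed from the aldehyde and the silyl ether should be trapped at C12 by the ketene silyl acetal (Mukaiyama-type three-component aldol-etherification) to give diester 8, now isolated. A separate kinetic Dieckmann condensation with LiN(SiMe3)2 in THF at −78 °C then closes the same C13–C14 bond and gives 9.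

Step 6. Reagent control may not fully override the substrate bias in the mismatched (12R)-enantiomer, or an uncatalysed background reduction may compete, so that the cis fraction is contaminated by its own enantiomer; hydroboration of the alkenes is a second hazard. The fallback sets out from 10 and comes back at 11, and it replaces catalyst control by substrate control plus a classical resolution. Ketone 10 is reduced with Li[B(s-Bu)3H] in THF at −78 °C, where hydride should enter anti to the alkenyl group and give the racemic cis alcohol, that is 11 together with its enantiomer, the (3R,5R)-alcohol F2. Esterification with (2S)-2-methoxy-2-phenylacetic acid (N-(3-dimethylaminopropyl)-N'-ethylcarbodiimide hydrochloride, 4-(dimethylamino)pyridine, CH2Cl2) should give the (3S,5S)-oxolan-3-yl (2S)-2-methoxy-2-phenylacetate F3 and its diastereomer, the (3R,5R)-oxolan-3-yl (2S)-2-methoxy-2-phenylacetate F4, which are separated by chromatography or crystallisation. Methanolysis of F3 (K2CO3, MeOH) returns 11.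

Step 14. Carboalumination of the dialkoxide may be slow or incomplete, the alkenylalane may be protonated before it couples, or transmetalation to palladium may be slow enough for homocoupling of 20 to take over. The fallback sets out from 15 and 20 and comes back at 22, and it separates carbometalation from coupling and reverses the polarity of the benzyl partner. Methylalumination of 15 (Me3Al, Cp2ZrCl2, CH2Cl2) is quenched with I2 to give the (E)-alkenyl iodide F5, which can be purified. Chloride 20 is converted with zinc dust and LiCl in THF into the benzylzinc chloride F6. Negishi coupling of F5 with an excess of F6 (Pd(OAc)2, 2-dicyclohexylphosphino-2',6'-dimethoxybiphenyl, THF, rt) should give 22 with retention of the E geometry.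

Further compounds
F1 | step 4 | methyl 2-methyl-2-[(trimethylsilyl)oxy]propanoate | COC(=O)C(C)(C)O[Si](C)(C)C
F2 | step 6 | (3R,5R)-5-[(2E,6E)-8-[(tert-butyldimethylsilyl)oxy]-6-methylocta-2,6-dien-2-yl]-2,2-dimethyloxolan-3-ol | CC(C)(C)[Si](C)(C)OC/C=C(\C)CC/C=C(\C)[C@H]1C[C@@H](O)C(C)(C)O1
F3 | step 6 | (3S,5S)-5-[(2E,6E)-8-[(tert-butyldimethylsilyl)oxy]-6-methylocta-2,6-dien-2-yl]-2,2-dimethyloxolan-3-yl (2S)-2-methoxy-2-phenylacetate | CC(C)(C)[Si](C)(C)OC/C=C(\C)CC/C=C(\C)[C@@H]1C[C@H](OC(=O)[C@@H](OC)c2ccccc2)C(C)(C)O1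
F4 | step 6 | (3R,5R)-5-[(2E,6E)-8-[(tert-butyldimethylsilyl)oxy]-6-methylocta-2,6-dien-2-yl]-2,2-dimethyloxolan-3-yl (2S)-2-methoxy-2-phenylacetate | CC(C)(C)[Si](C)(C)OC/C=C(\C)CC/C=C(\C)[C@H]1C[C@@H](OC(=O)[C@@H](OC)c2ccccc2)C(C)(C)O1
F5 | step 14 | (1E,4R,5E,9E)-10-[(2S,4S)-4-hydroxy-5,5-dimethyloxolan-2-yl]-1-iodo-2,6-dimethylundeca-1,5,9-trien-4-ol | I/C=C(\C)C[C@H](/C=C(\C)CC/C=C(\C)[C@@H]1C[C@H](O)C(C)(C)O1)O
F6 | step 14 | ({2-[(tert-butyldimethylsilyl)oxy]-5-methoxy-3-methylphenyl}methyl)zinc chloride, ArCH2ZnCl | COc1cc(C)c(O[Si](C)(C)C(C)(C)C)c(C[Zn]Cl)c1
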